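Ring C is disconnected at O1–C2 and at C4–C4a: ring A offers O1 and its ortho carbon C4a as an O–C=C 1,3-pair, and the C2–C3–C4 chain is a cinnamoyl unit. The cinnamoyl group is parked on O1 as an aryl ester, where it first serves as protecting group while the C5 oxygen is installed and silylated. In one flask a photo-Fries shift then moves the acyl carbon from O1 to C4a, and a chiral amine–thiourea closes the freed O1 onto C2 (6-endo oxa-Michael), setting (2S). The precursor is an open aryl (E)-cinnamate, silylated at the future C5 oxygen, whose ester oxygen becomes the ring oxygen.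

Key step: step 5

Remark: flavanone numbering is used throughout (O1, C2, C3, C4, C4a, C5 to C8, C8a; ring A is the benzo ring, ring C the pyranone ring, ring B the 2,6-dimethoxyphenyl group). Compounds 1, 2 and 4 are assumed to be commercially available.

Step 1
Reactants: 1 2,6-dimethoxybenzaldehyde; 2 malonic acid
Product: 3 (E)-3-(2,6-dimethoxyphenyl)prop-2-enoic acid
Conditions: pyridine, piperidine (cat.), 100 °C; then aq. HCl
Reagents that add atoms: none
Why: Knoevenagel–Doebner condensation with decarboxylation should give the thermodynamically favoured (E)-cinnamic acid, the two ortho methoxy groups only slowing the addition.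

Step 2
Reactants: 3 (E)-3-(2,6-dimethoxyphenyl)prop-2-enoic acid; 4 3-hydroxy-4,5-dimethoxybenzaldehyde
Product: 5 5-formyl-2,3-dimethoxyphenyl (E)-3-(2,6-dimethoxyphenyl)prop-2-enoate
Conditions: DCC, DMAP (cat.), CH2Cl2, 0 °C to rt
Reagents that add atoms: none
Why: Steglich esterification should acylate the only phenol, which is the oxygen that becomes O1, so the cinnamoyl unit is installed and this oxygen is masked in the same step.

Step 3
Reactants: 5 5-formyl-2,3-dimethoxyphenyl (E)-3-(2,6-dimethoxyphenyl)prop-2-enoate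
Product: 7 5-hydroxy-2,3-dimethoxyphenyl (E)-3-(2,6-dimethoxyphenyl)prop-2-enoate, via aryl formate 6 (not isolated)
Conditions: mCPBA, CH2Cl2, 0 °C to rt; then MeOH, Et3N (cat.), 0 °C
Reagents that add atoms: 3-chloroperoxybenzoic acid (mCPBA), O=C(OO)c1cccc(Cl)c1
Why: Dakin-type Baeyer–Villiger oxidation with migration of the para-methoxy-activated aryl group should give the aryl formate, which is far more labile to methanolysis than the aryl cinnamate, while the ester-conjugated alkene is a poor partner for the electrophilic peracid.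

Step 4
Reactants: 7 5-hydroxy-2,3-dimethoxyphenyl (E)-3-(2,6-dimethoxyphenyl)prop-2-enoate
Product: 8 5-[(tert-butyldimethylsilyl)oxy]-2,3-dimethoxyphenyl (E)-3-(2,6-dimethoxyphenyl)prop-2-enoate
Conditions: TBSCl, imidazole, DMF, 0 °C to rt
Reagents that add atoms: tert-butyldimethylsilyl chloride (TBSCl), CC(C)(C)[Si](C)(C)Cl
Why: Silylation of the free phenol blocks the future C5 oxygen, so that ring C can later close only through O1 and the 7,8-dimethoxy pattern is fixed.

Step 5
Reactants: 8 5-[(tert-butyldimethylsilyl)oxy]-2,3-dimethoxyphenyl (E)-3-(2,6-dimethoxyphenyl)prop-2-enoate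
Product: 10 (2S)-5-[(tert-butyldimethylsilyl)oxy]-2-(2,6-dimethoxyphenyl)-7,8-dimethoxy-2,3-dihydro-4H-chromen-4-one, via hydroxychalcone 9 (not isolated)
Conditions: hν (300 nm, Pyrex), degassed toluene (0.01 M), 15 °C; then lamp off, cinchona-derived amine–thiourea (9-amino-9-deoxy-epi-cinchona 3,5-bis(trifluoromethyl)phenyl thiourea, 10 mol %), 0 °C
Reagents that add atoms: none
Why: Excitation of the aryl cinnamate should cleave the ArO–C(=O) bond homolytically (photo-Fries rearrangement), the caged aryloxyl/cinnamoyl radical pair recombines at the free ortho carbon (future C4a) and tautomerisation gives hydroxychalcone 9, so that the acyl carbon C4 moves from O1 to C4a; in the dark the amine of the catalyst then deprotonates the O1–H phenol while its thiourea binds the enone carbonyl, and the phenoxide adds to C2 (oxa-Michael addition). The closest known reaction types are the photo-Fries rearrangement of aryl cinnamates to 2'-hydroxychalcones and the cinchona-base-catalysed enantioselective cyclisation of 2'-hydroxychalcones to flavanones. Ring C closes in a 6-endo-trig mode. The only new stereocentre, C2, is set by the catalyst, which must deliver O1 to the Si face of the β-carbon to give (2S), and the quinine- or quinidine-derived pseudoenantiomer is chosen accordingly. The step needs ortho rather than para acyl migration, which in-cage recombination next to the departing oxygen favours (a para isomer cannot cyclise and is separated), and it needs closure through O1 only, which the silyl ether on the other ortho oxygen secures. A racemic background closure should be held back because chalcone 9 is stabilised by its O–H···O=C hydrogen bond in toluene and neither acid nor free base is present before the catalyst is added.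

Step 6
Reactants: 10 (2S)-5-[(tert-butyldimethylsilyl)oxy]-2-(2,6-dimethoxyphenyl)-7,8-dimethoxy-2,3-dihydro-4H-chromen-4-one
Product: 11 (2S)-5-hydroxy-7,8,2',6'-tetramethoxyflavanone
Conditions: HF·pyridine, pyridine, THF, 0 °C
Reagents that add atoms: none
Why: Fluoride-mediated desilylation of the aryl silyl ether under buffered, nearly neutral conditions should free the C5 phenol without forming the phenoxide or enolate that would open ring C, so C2 keeps its configuration.

Compound list
1 | 2,6-dimethoxybenzaldehyde | COc1cccc(OC)c1C=O | starting material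
2 | malonic acid | OC(=O)CC(=O)O | starting material
3 | (E)-3-(2,6-dimethoxyphenyl)prop-2-enoic acid | COc1cccc(OC)c1/C=C/C(=O)O | intermediate
4 | 3-hydroxy-4,5-dimethoxybenzaldehyde | COc1cc(C=O)cc(O)c1OC | starting material
5 | 5-formyl-2,3-dimethoxyphenyl (E)-3-(2,6-dimethoxyphenyl)prop-2-enoate | COc1cc(C=O)cc(OC(=O)/C=C/c2c(OC)cccc2OC)c1OC | intermediate
6 | 5-(formyloxy)-2,3-dimethoxyphenyl (E)-3-(2,6-dimethoxyphenyl)prop-2-enoate (formed in the flask) | COc1cc(OC=O)cc(OC(=O)/C=C/c2c(OC)cccc2OC)c1OC | intermediate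
7 | 5-hydroxy-2,3-dimethoxyphenyl (E)-3-(2,6-dimethoxyphenyl)prop-2-enoate | COc1cc(O)cc(OC(=O)/C=C/c2c(OC)cccc2OC)c1OC | intermediate
8 | 5-[(tert-butyldimethylsilyl)oxy]-2,3-dimethoxyphenyl (E)-3-(2,6-dimethoxyphenyl)prop-2-enoate | COc1cc(O[Si](C)(C)C(C)(C)C)cc(OC(=O)/C=C/c2c(OC)cccc2OC)c1OC | intermediate
9 | (E)-1-{6-[(tert-butyldimethylsilyl)oxy]-2-hydroxy-3,4-dimethoxyphenyl}-3-(2,6-dimethoxyphenyl)prop-2-en-1-one (formed in the flask) | COc1cc(O[Si](C)(C)C(C)(C)C)c(C(=O)/C=C/c2c(OC)cccc2OC)c(O)c1OC | intermediate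
10 | (2S)-5-[(tert-butyldimethylsilyl)oxy]-2-(2,6-dimethoxyphenyl)-7,8-dimethoxy-2,3-dihydro-4H-chromen-4-one | COc1cc(O[Si](C)(C)C(C)(C)C)c2c(c1OC)O[C@H](c1c(OC)cccc1OC)CC2=O | intermediate
11 | (2S)-5-hydroxy-7,8,2',6'-tetramethoxyflavanone, that is (2S)-2-(2,6-dimethoxyphenyl)-5-hydroxy-7,8-dimethoxy-2,3-dihydro-4H-chromen-4-one | COc1cc(O)c2c(c1OC)O[C@H](c1c(OC)cccc1OC)CC2=O | target

Total step count: 6
Longest linear sequence: 6 steps (1 → 3 → 5 → 7 → 8 → 10 → 11)

Steps most likely to fail

Step 5. The photochemical acyl shift may go to the para carbon, or stall through E/Z isomerisation of the cinnamate and light absorption by the chalcone. The ring closure may also show weak facial selectivity at the hindered, electron-rich β-carbon. The fallback replaces both events by thermal acylation, racemic closure and kinetic resolution; it sets out from 3 and comes back at 11. Acid 3 would be converted with oxalyl chloride (cat. DMF, CH2Cl2) into (E)-3-(2,6-dimethoxyphenyl)prop-2-enoyl chloride F1. Friedel–Crafts acylation of commercial 1,2,3,5-tetramethoxybenzene with F1 and AlCl3 (Et2O/CH2Cl2, 0 °C to rt) should give (E)-3-(2,6-dimethoxyphenyl)-1-(2,3,4,6-tetramethoxyphenyl)prop-2-en-1-one F2. In the same flask F2 should lose the methyl group of the ortho methoxy group flanked by the ketone and a second methoxy group (chelation-assisted), giving (E)-3-(2,6-dimethoxyphenyl)-1-(2-hydroxy-3,4,6-trimethoxyphenyl)prop-2-en-1-one F3. NaOAc in refluxing EtOH should close ring C to racemic 2-(2,6-dimethoxyphenyl)-5,7,8-trimethoxy-2,3-dihydro-4H-chromen-4-one F4. Kinetic resolution by asymmetric transfer hydrogenation would follow [RuCl(p-cymene)(TsDPEN), HCO2H/Et3N, the ligand enantiomer that reduces the (2R)-ketone faster, run to about half conversion]. It should turn the unwanted enantiomer into (2R,4R)-2-(2,6-dimethoxyphenyl)-5,7,8-trimethoxy-3,4-dihydro-2H-chromen-4-ol F5 and leave (2S)-2-(2,6-dimethoxyphenyl)-5,7,8-trimethoxy-2,3-dihydro-4H-chromen-4-one F6. BCl3 (CH2Cl2, −78 °C) should then cleave only the methyl ether peri to the ketone of F6 to give 11.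

Step 3. The peracid may epoxidise the styrenyl double bond, or the cinnamoyl ester may be lost during formate methanolysis. The fallback carries out the oxidation before the cinnamate is attached; it sets out from 4 and comes back at 8. Benzylation of 4 (BnBr, K2CO3, DMF) should give 3-(benzyloxy)-4,5-dimethoxybenzaldehyde F7. mCPBA (CH2Cl2) should give 3-(benzyloxy)-4,5-dimethoxyphenyl formate F8, cleaved in the same flask (K2CO3, MeOH) to 3-(benzyloxy)-4,5-dimethoxyphenol F9. TBSCl/imidazole should give [3-(benzyloxy)-4,5-dimethoxyphenoxy](tert-butyl)dimethylsilane F10. Hydrogenolysis (H2, Pd/C, EtOAc) should free the other oxygen as 5-[(tert-butyldimethylsilyl)oxy]-2,3-dimethoxyphenol F11, and DCC/DMAP esterification of F11 with 3 gives 8.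

Step 6. Configuration at C2 may be lost through reversible ring opening (retro-oxa-Michael) once the peri phenol is set free under fluoride. The fallback uses a benzyl ether removed by neutral hydrogenolysis; it sets out from 7 and comes back at 11. Benzylation of 7 (BnBr, K2CO3, acetone, rt) should give 5-(benzyloxy)-2,3-dimethoxyphenyl (E)-3-(2,6-dimethoxyphenyl)prop-2-enoate F12. The conditions of step 5 should give, by way of (E)-1-[6-(benzyloxy)-2-hydroxy-3,4-dimethoxyphenyl]-3-(2,6-dimethoxyphenyl)prop-2-en-1-one F13, the flavanone (2S)-5-(benzyloxy)-2-(2,6-dimethoxyphenyl)-7,8-dimethoxy-2,3-dihydro-4H-chromen-4-one F14. H2 over Pd/C (EtOAc, rt) should then remove the benzyl group to give 11.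

Further compounds
F1 | step 5 | (E)-3-(2,6-dimethoxyphenyl)prop-2-enoyl chloride | COc1cccc(OC)c1/C=C/C(Cl)=O
F2 | step 5 | (E)-3-(2,6-dimethoxyphenyl)-1-(2,3,4,6-tetramethoxyphenyl)prop-2-en-1-one | COc1cc(OC)c(C(=O)/C=C/c2c(OC)cccc2OC)c(OC)c1OC
F3 | step 5 | (E)-3-(2,6-dimethoxyphenyl)-1-(2-hydroxy-3,4,6-trimethoxyphenyl)prop-2-en-1-one | COc1cc(OC)c(C(=O)/C=C/c2c(OC)cccc2OC)c(O)c1OC
F4 | step 5 | racemic 2-(2,6-dimethoxyphenyl)-5,7,8-trimethoxy-2,3-dihydro-4H-chromen-4-one | COc1cc(OC)c2c(c1OC)OC(c1c(OC)cccc1OC)CC2=O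
F5 | step 5 | (2R,4R)-2-(2,6-dimethoxyphenyl)-5,7,8-trimethoxy-3,4-dihydro-2H-chromen-4-ol | COc1cc(OC)c2c(c1OC)O[C@@H](c1c(OC)cccc1OC)C[C@H]2O
F6 | step 5 | (2S)-2-(2,6-dimethoxyphenyl)-5,7,8-trimethoxy-2,3-dihydro-4H-chromen-4-one | COc1cc(OC)c2c(c1OC)O[C@H](c1c(OC)cccc1OC)CC2=O
F7 | step 3 | 3-(benzyloxy)-4,5-dimethoxybenzaldehyde | COc1cc(C=O)cc(OCc2ccccc2)c1OC
F8 | step 3 | 3-(benzyloxy)-4,5-dimethoxyphenyl formate | COc1cc(OC=O)cc(OCc2ccccc2)c1OC
F9 | step 3 | 3-(benzyloxy)-4,5-dimethoxyphenol | COc1cc(O)cc(OCc2ccccc2)c1OC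
F10 | step 3 | [3-(benzyloxy)-4,5-dimethoxyphenoxy](tert-butyl)dimethylsilane | COc1cc(O[Si](C)(C)C(C)(C)C)cc(OCc2ccccc2)c1OC
F11 | step 3 | 5-[(tert-butyldimethylsilyl)oxy]-2,3-dimethoxyphenol | COc1cc(O[Si](C)(C)C(C)(C)C)cc(O)c1OC
F12 | step 6 | 5-(benzyloxy)-2,3-dimethoxyphenyl (E)-3-(2,6-dimethoxyphenyl)prop-2-enoate | COc1cc(OCc2ccccc2)cc(OC(=O)/C=C/c2c(OC)cccc2OC)c1OC
F13 | step 6 | (E)-1-[6-(benzyloxy)-2-hydroxy-3,4-dimethoxyphenyl]-3-(2,6-dimethoxyphenyl)prop-2-en-1-one | COc1cc(OCc2ccccc2)c(C(=O)/C=C/c2c(OC)cccc2OC)c(O)c1OC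
F14 | step 6 | (2S)-5-(benzyloxy)-2-(2,6-dimethoxyphenyl)-7,8-dimethoxy-2,3-dihydro-4H-chromen-4-one | COc1cc(OCc2ccccc2)c2c(c1OC)O[C@H](c1c(OC)cccc1OC)CC2=O
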